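**Retrosynthetic overview** (octalin numbering: C-1 carries the side chain, C-1=C-2 is the ring alkene, C-4a/C-8a are the ring-fusion carbons, C-5 is the gem-dimethyl carbon)
1. The (3E,5E)-diene is cut at C4–C5 of the octadienoate: Zr-catalysed carboalumination of a homopropargyl octalin, then Pd coupling with an (R,E)-vinyl iodide from methyl (S)-3-hydroxy-2-methylpropanoate; the methyl ester is unveiled last.
2. The homopropargyl octalin comes from the allylic bromide at the C-1 methylene and lithiated 1-(trimethylsilyl)propyne; the bromide comes from the C-1 ester.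
3. Key disconnection: both rings from an acyclic chain in one flask. Ring A closes first by a 6-exo radical conjugate addition (C-4a–C-8a); ring B closes second by an intramolecular Horner–Wadsworth–Emmons (HWE) olefination (C-1=C-2).
4. Enabling feature: the tetrasubstituted C-1=C-2 alkene of ring B bears the chain methylene on C-1 and sits next to the quaternary C-8a. With that methylene at the ester level, C-1=C-2 is an HWE olefin (C-2 ketone plus C-1 phosphonoacetate) and C-8a is the β-carbon of the same enoate. C-4a then closes ring A (C-4a, C-5, C-6, C-7, C-8, C-8a) onto C-8a.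
5. The acyclic precursor is built from tert-butyl 3-methylbut-2-enoate by conjugate addition, α-alkylation, Knoevenagel condensation, Wacker oxidation and conversion of the C-4a carboxyl into a redox-active ester.

Key step: step 8

Remark (assumption): tert-butyl 3-methylbut-2-enoate and 4-iodobut-1-ene are treated as catalogue compounds; the sense of induction of the bis(oxazoline) ligand in step 8 rests on a quadrant model and is not predicted with certainty, so the ligand enantiomer that gives (4aS,8aS)-16 is chosen from the result of a first run, both being equally available.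

Step 1
Reactants: 1 tert-butyl 3-methylbut-2-enoate; 2 2-(3-chloropropyl)-2-methyl-1,3-dioxolane
Product: 5 tert-butyl 3,3-dimethyl-6-(2-methyl-1,3-dioxolan-2-yl)hexanoate, via Grignard reagent 3 (not isolated), via silyl ketene acetal 4 (not isolated)
Conditions: Mg, THF, reflux; then 1, CuBr·SMe2 (10 mol%), TMSCl, DMPU, THF, −78 → −20 °C; aq. NH4Cl
Reagents that add atoms: none
Why: Copper-catalysed, chlorosilane-accelerated conjugate addition of a Grignard reagent to the β,β-disubstituted enoate should build the quaternary gem-dimethyl carbon (future C-5), the bulky tert-butyl ester suppressing 1,2-addition; no stereocentre is formed.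

Step 2
Reactants: 5 tert-butyl 3,3-dimethyl-6-(2-methyl-1,3-dioxolan-2-yl)hexanoate; 6 4-iodobut-1-ene
Product: 8 tert-butyl 2-(but-3-en-1-yl)-3,3-dimethyl-6-(2-methyl-1,3-dioxolan-2-yl)hexanoate (racemic), via lithium enolate 7 (not isolated)
Conditions: LDA, THF, −78 °C; then 6, DMPU, −78 → 23 °C
Reagents that add atoms: none
Why: Ester enolate alkylation with a primary iodide should install the masked 3-oxobutyl arm at the carbon that becomes C-4a; the new stereocentre is made as a racemate on purpose, because it is erased at the radical stage of step 8.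

Step 3
Reactants: 8 tert-butyl 2-(but-3-en-1-yl)-3,3-dimethyl-6-(2-methyl-1,3-dioxolan-2-yl)hexanoate
Product: 9 tert-butyl 2-(but-3-en-1-yl)-3,3-dimethyl-7-oxooctanoate (racemic)
Conditions: PPTS (20 mol%), acetone/H2O (10:1), 50 °C
Reagents that add atoms: water, SMILES O
Why: Acid-catalysed ketal hydrolysis should free the methyl ketone while the tert-butyl ester and the terminal alkene stay untouched.

Step 4
Reactants: 9 tert-butyl 2-(but-3-en-1-yl)-3,3-dimethyl-7-oxooctanoate; 10 triethyl phosphonoacetate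
Product: 11 1-tert-butyl 9-ethyl 2-(but-3-en-1-yl)-8-(diethoxyphosphoryl)-3,3,7-trimethylnon-7-enedioate (racemic; E/Z mixture)
Conditions: TiCl4 (2 equiv), pyridine (4 equiv), THF, 0 → 23 °C
Reagents that add atoms: none
Why: The TiCl4/amine Knoevenagel condensation is the established way to condense dialkyl ketones with phosphonoacetates and should give the tetrasubstituted alkylidene phosphonoacetate as an E/Z mixture (both isomers serve in step 8), the second ketone still being masked as the terminal alkene.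

Step 5
Reactants: 11 1-tert-butyl 9-ethyl 2-(but-3-en-1-yl)-8-(diethoxyphosphoryl)-3,3,7-trimethylnon-7-enedioate
Product: 12 1-tert-butyl 9-ethyl 8-(diethoxyphosphoryl)-3,3,7-trimethyl-2-(3-oxobutyl)non-7-enedioate (racemic; E/Z mixture)
Conditions: PdCl2 (10 mol%), CuCl (1 equiv), O2 (1 atm), DMF/H2O (7:1), 23 °C
Reagents that add atoms: water, SMILES O
Why: Tsuji–Wacker oxidation should convert the monosubstituted alkene into the methyl ketone with Markovnikov selectivity, the electron-poor tetrasubstituted alkene being inert to Pd(II).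

Step 6
Reactants: 12 1-tert-butyl 9-ethyl 8-(diethoxyphosphoryl)-3,3,7-trimethyl-2-(3-oxobutyl)non-7-enedioate
Product: 13 8-(diethoxyphosphoryl)-9-ethoxy-3,3,7-trimethyl-9-oxo-2-(3-oxobutyl)non-7-enoic acid (racemic; E/Z mixture)
Conditions: TFA/CH2Cl2 (1:4), 0 → 23 °C
Reagents that add atoms: none
Why: Acidolysis of the tert-butyl ester (E1 loss of isobutene) should liberate the acid without touching the ethyl and phosphonate esters.

Step 7
Reactants: 13 8-(diethoxyphosphoryl)-9-ethoxy-3,3,7-trimethyl-9-oxo-2-(3-oxobutyl)non-7-enoic acid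
Product: 14 1-(1,3-dioxoisoindolin-2-yl) 9-ethyl 8-(diethoxyphosphoryl)-3,3,7-trimethyl-2-(3-oxobutyl)non-7-enedioate (racemic; E/Z mixture)
Conditions: N-hydroxyphthalimide, DIC, DMAP (10 mol%), CH2Cl2, 0 → 23 °C
Reagents that add atoms: N-hydroxyphthalimide, SMILES O=C1N(O)C(=O)c2ccccc12
Why: Carbodiimide esterification should give the redox-active ester that serves as the latent radical at the future C-4a.

Step 8
Reactants: 14 1-(1,3-dioxoisoindolin-2-yl) 9-ethyl 8-(diethoxyphosphoryl)-3,3,7-trimethyl-2-(3-oxobutyl)non-7-enedioate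
Product: 16 ethyl (4aS,8aS)-2,5,5,8a-tetramethyl-3,4,4a,5,6,7,8,8a-octahydronaphthalene-1-carboxylate, via monocyclic phosphonoacetate 15 (not isolated)
Conditions: Mg(NTf2)2 (1.1 equiv), t-Bu-box (1.2 equiv, the enantiomer that gives the 4aS,8aS configuration), 4 Å MS, CH2Cl2; Ru(bpy)3(PF6)2 (2 mol%), Hantzsch ester (1.5 equiv, slow addition), blue LEDs, −40 °C; then solvent exchange to MeCN, LiCl, DBU, 23 → 50 °C (same flask)
Reagents that add atoms: none
Why: Proposed new method: single-electron reduction of the redox-active ester and loss of CO2 should give the planar secondary radical at the future C-4a, which closes ring A by 6-exo-trig conjugate (Giese) addition onto the β-carbon (future C-8a) of the Mg-chelated alkylidene phosphonoacetate; reduction or H-transfer at the adduct radical leaves phosphonoacetate 15, whose LiCl/DBU-generated anion closes ring B by intramolecular HWE olefination of the methyl ketone (six-membered ring, addition then syn-loss of phosphate), which fixes the double bond at C-1=C-2. The closest known reaction types are chiral-Lewis-acid-controlled radical conjugate additions (Mg–bis(oxazoline) templates; redox-active esters with Hantzsch ester under visible light) and the anionic Michael/intramolecular HWE annulation of 2-phosphonoacrylates; new are their combination, the β,β-disubstituted acceptor and the closure of two rings. C-8a should be set by the C2-symmetric ligand: the tethered radical must approach from the tether side, where one of the two quadrants is blocked, and because the P=O/C=O chelate is pseudo-C2-symmetric both alkene isomers should be attacked in the same absolute sense. C-4a should follow from the chair-like transition state with the 3-oxobutyl arm and the acceptor carbon equatorial (trans ring fusion), and both C-4a epimers of 14 converge through the common radical. The step needs 6-exo closure to beat 1,5-hydrogen transfer and premature reduction (secured by the doubly activated, Lewis-acid-bound acceptor, the gem-dimethyl group and slow addition of the reductant) and it needs face selectivity (secured by full complexation with a stoichiometric chiral Lewis acid, since unbound substrate would cyclise without induction).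

Step 9
Reactants: 16 ethyl (4aS,8aS)-2,5,5,8a-tetramethyl-3,4,4a,5,6,7,8,8a-octahydronaphthalene-1-carboxylate
Product: 17 [(4aS,8aS)-2,5,5,8a-tetramethyl-3,4,4a,5,6,7,8,8a-octahydronaphthalen-1-yl]methanol
Conditions: LiAlH4, Et2O, 0 → 23 °C
Reagents that add atoms: none
Why: Hydride reduction of the hindered conjugated ester (1,2-selective) should give the primary allylic alcohol without touching the two stereocentres.

Step 10
Reactants: 17 [(4aS,8aS)-2,5,5,8a-tetramethyl-3,4,4a,5,6,7,8,8a-octahydronaphthalen-1-yl]methanol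
Product: 18 (4aS,8aS)-1-(bromomethyl)-2,5,5,8a-tetramethyl-3,4,4a,5,6,7,8,8a-octahydronaphthalene
Conditions: PBr3 (0.4 equiv), pyridine (cat.), Et2O, −10 → 0 °C; used crude
Reagents that add atoms: phosphorus tribromide, SMILES BrP(Br)Br
Why: PBr3 should convert the primary allylic alcohol into the bromide by SN2 displacement of the phosphite ester, the isomer with the tetrasubstituted ring alkene being the thermodynamically favoured allylic bromide.

Step 11
Reactants: 18 (4aS,8aS)-1-(bromomethyl)-2,5,5,8a-tetramethyl-3,4,4a,5,6,7,8,8a-octahydronaphthalene; 19 trimethyl(prop-1-yn-1-yl)silane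
Product: 22 (4aS,8aS)-1-(but-3-yn-1-yl)-2,5,5,8a-tetramethyl-3,4,4a,5,6,7,8,8a-octahydronaphthalene, via lithiated silylpropyne 20 (not isolated), via silylated alkyne 21 (not isolated)
Conditions: 19, n-BuLi, THF, −78 → −20 °C; then 18, −78 → 0 °C; then MeOH, K2CO3 (cat.), 23 °C
Reagents that add atoms: none
Why: Lithiated 1-(trimethylsilyl)propyne should alkylate the allylic bromide at its propargylic carbon (SN2 at the primary centre, the silyl group suppressing the allenyl pathway), and base-catalysed methanolysis of the C–Si bond in the same flask should free the terminal alkyne.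

Step 12
Reactants: 23 methyl (S)-3-hydroxy-2-methylpropanoate
Product: 24 methyl (S)-3-[(tert-butyldimethylsilyl)oxy]-2-methylpropanoate
Conditions: TBSCl, imidazole, CH2Cl2, 0 → 23 °C
Reagents that add atoms: tert-butyldimethylsilyl chloride, SMILES CC(C)(C)[Si](C)(C)Cl
Why: Imidazole-assisted silylation should protect the primary alcohol; the stereocentre comes from the chiral pool and is not involved.

Step 13
Reactants: 24 methyl (S)-3-[(tert-butyldimethylsilyl)oxy]-2-methylpropanoate
Product: 25 (S)-3-[(tert-butyldimethylsilyl)oxy]-2-methylpropanal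
Conditions: DIBAL-H (1.05 equiv), CH2Cl2, −78 °C; Rochelle salt
Reagents that add atoms: none
Why: DIBAL-H reduction at −78 °C should stop at the aldehyde through the stable tetrahedral aluminate, and the cold, non-basic work-up should keep the α-stereocentre intact.

Step 14
Reactants: 25 (S)-3-[(tert-butyldimethylsilyl)oxy]-2-methylpropanal
Product: 26 tert-butyl{[(2R,3E)-4-iodo-2-methylbut-3-en-1-yl]oxy}dimethylsilane
Conditions: CrCl2 (6 equiv), CHI3 (2 equiv), THF/dioxane (1:6), 0 → 23 °C
Reagents that add atoms: iodoform, SMILES IC(I)I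
Why: Takai olefination (gem-dichromium carbenoid) should give the (E)-vinyl iodide under near-neutral conditions that do not epimerise the α-stereocentre, which becomes C-2 (R) of the target chain.

Step 15
Reactants: 22 (4aS,8aS)-1-(but-3-yn-1-yl)-2,5,5,8a-tetramethyl-3,4,4a,5,6,7,8,8a-octahydronaphthalene; 26 tert-butyl{[(2R,3E)-4-iodo-2-methylbut-3-en-1-yl]oxy}dimethylsilane
Product: 28 tert-butyl({(2R,3E,5E)-2,6-dimethyl-8-[(4aS,8aS)-2,5,5,8a-tetramethyl-3,4,4a,5,6,7,8,8a-octahydronaphthalen-1-yl]octa-3,5-dien-1-yl}oxy)dimethylsilane, via alkenylalane 27 (not isolated)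
Conditions: AlMe3 (3 equiv), Cp2ZrCl2 (0.25 equiv), CH2Cl2, 0 → 23 °C; then 26, Pd(PPh3)4 (5 mol%), ZnCl2 (0.5 equiv), THF, 23 °C
Reagents that add atoms: trimethylaluminium, SMILES C[Al](C)C
Why: Zr-catalysed syn-carboalumination (Negishi) of the terminal alkyne should place the methyl group on the internal carbon with aluminium cis to it, fixing the 5E alkene, and the Pd-catalysed coupling of the alkenylalane with the (E)-vinyl iodide proceeds with retention at both partners to give the (3E,5E)-diene.

Step 16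
Reactants: 28 tert-butyl({(2R,3E,5E)-2,6-dimethyl-8-[(4aS,8aS)-2,5,5,8a-tetramethyl-3,4,4a,5,6,7,8,8a-octahydronaphthalen-1-yl]octa-3,5-dien-1-yl}oxy)dimethylsilane
Product: 29 (2R,3E,5E)-2,6-dimethyl-8-[(4aS,8aS)-2,5,5,8a-tetramethyl-3,4,4a,5,6,7,8,8a-octahydronaphthalen-1-yl]octa-3,5-dien-1-ol
Conditions: TBAF, THF, 0 → 23 °C
Reagents that add atoms: none
Why: Fluoride-mediated desilylation should free the primary alcohol, the allylic stereocentre carrying no acidifying group at this stage.

Step 17
Reactants: 29 (2R,3E,5E)-2,6-dimethyl-8-[(4aS,8aS)-2,5,5,8a-tetramethyl-3,4,4a,5,6,7,8,8a-octahydronaphthalen-1-yl]octa-3,5-dien-1-ol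
Product: 31 (2R,3E,5E)-2,6-dimethyl-8-[(4aS,8aS)-2,5,5,8a-tetramethyl-3,4,4a,5,6,7,8,8a-octahydronaphthalen-1-yl]octa-3,5-dienoic acid, via aldehyde 30 (not isolated)
Conditions: TEMPO (20 mol%), PhI(OAc)2 (2.2 equiv), MeCN/pH 7 buffer (1:1), 0 → 23 °C
Reagents that add atoms: water, SMILES O
Why: TEMPO/PhI(OAc)2 oxidation in buffered aqueous acetonitrile should take the alcohol through the aldehyde hydrate to the acid under near-neutral conditions, chosen to avoid enolisation of the β,γ-unsaturated aldehyde (loss of C-2 configuration or migration of the diene into conjugation).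

Step 18
Reactants: 31 (2R,3E,5E)-2,6-dimethyl-8-[(4aS,8aS)-2,5,5,8a-tetramethyl-3,4,4a,5,6,7,8,8a-octahydronaphthalen-1-yl]octa-3,5-dienoic acid
Product: 32 methyl (2R,3E,5E)-2,6-dimethyl-8-[(4aS,8aS)-2,5,5,8a-tetramethyl-3,4,4a,5,6,7,8,8a-octahydronaphthalen-1-yl]octa-3,5-dienoate (CNP0152124.1)
Conditions: TMSCHN2, toluene/MeOH (4:1), 0 °C
Reagents that add atoms: (trimethylsilyl)diazomethane, SMILES C[Si](C)(C)C=[N+]=[N-]
Why: Methylation with (trimethylsilyl)diazomethane esterifies the acid without base, so the doubly activated C-2 stereocentre should not epimerise.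

**Compound list**
1 | tert-butyl 3-methylbut-2-enoate | CC(C)=CC(=O)OC(C)(C)C | starting material
2 | 2-(3-chloropropyl)-2-methyl-1,3-dioxolane | CC1(CCCCl)OCCO1 | starting material
3 | [3-(2-methyl-1,3-dioxolan-2-yl)propyl]magnesium chloride | CC1(CCC[Mg]Cl)OCCO1 | intermediate
4 | {[1-tert-butoxy-3,3-dimethyl-6-(2-methyl-1,3-dioxolan-2-yl)hex-1-en-1-yl]oxy}trimethylsilane | CC1(CCCC(C)(C)C=C(OC(C)(C)C)O[Si](C)(C)C)OCCO1 | intermediate
5 | tert-butyl 3,3-dimethyl-6-(2-methyl-1,3-dioxolan-2-yl)hexanoate | CC1(CCCC(C)(C)CC(=O)OC(C)(C)C)OCCO1 | intermediate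
6 | 4-iodobut-1-ene | C=CCCI | starting material
7 | lithium enolate of 5 | CC1(CCCC(C)(C)C=C(O[Li])OC(C)(C)C)OCCO1 | intermediate
8 | tert-butyl 2-(but-3-en-1-yl)-3,3-dimethyl-6-(2-methyl-1,3-dioxolan-2-yl)hexanoate (racemic) | CC1(CCCC(C)(C)C(CCC=C)C(=O)OC(C)(C)C)OCCO1 | intermediate
9 | tert-butyl 2-(but-3-en-1-yl)-3,3-dimethyl-7-oxooctanoate (racemic) | CC(=O)CCCC(C)(C)C(CCC=C)C(=O)OC(C)(C)C | intermediate
10 | triethyl phosphonoacetate | CCOC(=O)CP(=O)(OCC)OCC | starting material
11 | 1-tert-butyl 9-ethyl 2-(but-3-en-1-yl)-8-(diethoxyphosphoryl)-3,3,7-trimethylnon-7-enedioate (racemic; E/Z mixture) | CCOC(=O)C(=C(C)CCCC(C)(C)C(CCC=C)C(=O)OC(C)(C)C)P(=O)(OCC)OCC | intermediate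
12 | 1-tert-butyl 9-ethyl 8-(diethoxyphosphoryl)-3,3,7-trimethyl-2-(3-oxobutyl)non-7-enedioate (racemic; E/Z mixture) | CCOC(=O)C(=C(C)CCCC(C)(C)C(CCC(C)=O)C(=O)OC(C)(C)C)P(=O)(OCC)OCC | intermediate
13 | 8-(diethoxyphosphoryl)-9-ethoxy-3,3,7-trimethyl-9-oxo-2-(3-oxobutyl)non-7-enoic acid (racemic; E/Z mixture) | CCOC(=O)C(=C(C)CCCC(C)(C)C(CCC(C)=O)C(O)=O)P(=O)(OCC)OCC | intermediate
14 | 1-(1,3-dioxoisoindolin-2-yl) 9-ethyl 8-(diethoxyphosphoryl)-3,3,7-trimethyl-2-(3-oxobutyl)non-7-enedioate (racemic; E/Z mixture) | CCOC(=O)C(=C(C)CCCC(C)(C)C(CCC(C)=O)C(=O)ON1C(=O)c2ccccc2C1=O)P(=O)(OCC)OCC | intermediate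
15 | ethyl 2-(diethoxyphosphoryl)-2-[(1S,2S)-1,3,3-trimethyl-2-(3-oxobutyl)cyclohexyl]acetate | CCOC(=O)C(P(=O)(OCC)OCC)[C@@]1(C)CCCC(C)(C)[C@@H]1CCC(C)=O | intermediate
16 | ethyl (4aS,8aS)-2,5,5,8a-tetramethyl-3,4,4a,5,6,7,8,8a-octahydronaphthalene-1-carboxylate | CCOC(=O)C1=C(C)CC[C@H]2C(C)(C)CCC[C@]12C | intermediate
17 | [(4aS,8aS)-2,5,5,8a-tetramethyl-3,4,4a,5,6,7,8,8a-octahydronaphthalen-1-yl]methanol | OCC1=C(C)CC[C@H]2C(C)(C)CCC[C@]12C | intermediate
18 | (4aS,8aS)-1-(bromomethyl)-2,5,5,8a-tetramethyl-3,4,4a,5,6,7,8,8a-octahydronaphthalene | BrCC1=C(C)CC[C@H]2C(C)(C)CCC[C@]12C | intermediate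
19 | trimethyl(prop-1-yn-1-yl)silane | CC#C[Si](C)(C)C | starting material
20 | [3-(trimethylsilyl)prop-2-yn-1-yl]lithium | [Li]CC#C[Si](C)(C)C | intermediate
21 | trimethyl{4-[(4aS,8aS)-2,5,5,8a-tetramethyl-3,4,4a,5,6,7,8,8a-octahydronaphthalen-1-yl]but-1-yn-1-yl}silane | C[Si](C)(C)C#CCCC1=C(C)CC[C@H]2C(C)(C)CCC[C@]12C | intermediate
22 | (4aS,8aS)-1-(but-3-yn-1-yl)-2,5,5,8a-tetramethyl-3,4,4a,5,6,7,8,8a-octahydronaphthalene | C#CCCC1=C(C)CC[C@H]2C(C)(C)CCC[C@]12C | intermediate
23 | methyl (S)-3-hydroxy-2-methylpropanoate | COC(=O)[C@@H](C)CO | starting material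
24 | methyl (S)-3-[(tert-butyldimethylsilyl)oxy]-2-methylpropanoate | COC(=O)[C@@H](C)CO[Si](C)(C)C(C)(C)C | intermediate
25 | (S)-3-[(tert-butyldimethylsilyl)oxy]-2-methylpropanal | O=C[C@@H](C)CO[Si](C)(C)C(C)(C)C | intermediate
26 | tert-butyl{[(2R,3E)-4-iodo-2-methylbut-3-en-1-yl]oxy}dimethylsilane | I/C=C/[C@@H](C)CO[Si](C)(C)C(C)(C)C | intermediate
27 | dimethyl{(1E)-2-methyl-4-[(4aS,8aS)-2,5,5,8a-tetramethyl-3,4,4a,5,6,7,8,8a-octahydronaphthalen-1-yl]but-1-en-1-yl}alumane | C[Al](C)/C=C(\C)CCC1=C(C)CC[C@H]2C(C)(C)CCC[C@]12C | intermediate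
28 | tert-butyl({(2R,3E,5E)-2,6-dimethyl-8-[(4aS,8aS)-2,5,5,8a-tetramethyl-3,4,4a,5,6,7,8,8a-octahydronaphthalen-1-yl]octa-3,5-dien-1-yl}oxy)dimethylsilane | CC(C)(C)[Si](C)(C)OC[C@H](C)/C=C/C=C(\C)CCC1=C(C)CC[C@H]2C(C)(C)CCC[C@]12C | intermediate
29 | (2R,3E,5E)-2,6-dimethyl-8-[(4aS,8aS)-2,5,5,8a-tetramethyl-3,4,4a,5,6,7,8,8a-octahydronaphthalen-1-yl]octa-3,5-dien-1-ol | OC[C@H](C)/C=C/C=C(\C)CCC1=C(C)CC[C@H]2C(C)(C)CCC[C@]12C | intermediate
30 | (2R,3E,5E)-2,6-dimethyl-8-[(4aS,8aS)-2,5,5,8a-tetramethyl-3,4,4a,5,6,7,8,8a-octahydronaphthalen-1-yl]octa-3,5-dienal | O=C[C@H](C)/C=C/C=C(\C)CCC1=C(C)CC[C@H]2C(C)(C)CCC[C@]12C | intermediate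
31 | (2R,3E,5E)-2,6-dimethyl-8-[(4aS,8aS)-2,5,5,8a-tetramethyl-3,4,4a,5,6,7,8,8a-octahydronaphthalen-1-yl]octa-3,5-dienoic acid | OC(=O)[C@H](C)/C=C/C=C(\C)CCC1=C(C)CC[C@H]2C(C)(C)CCC[C@]12C | intermediate
32 | methyl (2R,3E,5E)-2,6-dimethyl-8-[(4aS,8aS)-2,5,5,8a-tetramethyl-3,4,4a,5,6,7,8,8a-octahydronaphthalen-1-yl]octa-3,5-dienoate | COC(=O)[C@H](C)/C=C/C=C(\C)CCC1=C(C)CC[C@H]2C(C)(C)CCC[C@]12C | target

**Step count:** 18 steps in total. Longest linear sequence: 15 steps (steps 1–11 and 15–18).

**Steps most likely to fail**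

Step 8 (Proposed new method). Several processes may go wrong. Face discrimination at the complexed acceptor may be insufficient, or unbound substrate may cyclise without induction. The radical may undergo 1,5-hydrogen transfer or be reduced before ring closure. The dihydropyridine may transfer hydride to the acceptor. The olefination at the congested phosphonoacetate carbon may be slow. The fallback uses known chemistry and sets out from 14. The radical ring closure is run without the chiral Lewis acid under standard reductive photoredox conditions (Ru(bpy)3(PF6)2, Hantzsch ester, i-Pr2NEt·HBF4, CH2Cl2, blue LEDs, 23 °C) and the product is isolated as the racemic trans-configured monocyclic phosphonoacetate F1. Sodium hydride in THF at reflux then closes ring B by the intramolecular HWE reaction to the racemic octalin ester F2. LiAlH4 reduces it to the racemic allylic alcohol F3. Preparative chromatography on a polysaccharide-based chiral stationary phase separates the enantiomers; the (4aS,8aS)-enantiomer is 17, where the route is rejoined.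

Step 2. The hindered enolate may alkylate slowly, and the homoallylic iodide may be lost by E2 elimination. The fallback sets out from 5. Its enolate 7 is alkylated instead with the much more reactive allylic chloride 1,3-dichlorobut-2-ene, which carries the methyl ketone masked as a vinyl chloride, to give the chlorobutenyl ester F4. Ketal hydrolysis as in step 3 gives the chlorobutenyl ketone F5, and the condensation of step 4 gives the chlorobutenyl alkylidene phosphonoacetate F6. Mercury(II)-assisted hydrolysis of the vinyl chloride in formic acid (Hg(OAc)2 cat., 90% HCO2H, 23 °C) unmasks the methyl ketone and removes the tert-butyl group in the same operation. This returns to the route at 13, so the Wacker step is not needed.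

Step 1. The β,β-disubstituted enoate may react slowly, and 1,2-addition or Wurtz coupling may consume the Grignard reagent. The fallback sets out from 2. Grignard reagent 3 is added without copper to the far more electrophilic 2,2-dimethyl-5-(propan-2-ylidene)-1,3-dioxane-4,6-dione (THF, 0 °C), which forms the quaternary carbon as the Meldrum's acid adduct F7. Heating in tert-butanol/toluene (100 °C) opens it to the malonic half-ester F8. Decarboxylation (Cu2O cat., MeCN, 80 °C) returns to the route at 5.

Further compounds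
F1 | step 8 | racemic ethyl 2-(diethoxyphosphoryl)-2-[(1S*,2S*)-1,3,3-trimethyl-2-(3-oxobutyl)cyclohexyl]acetate | CCOC(=O)C(P(=O)(OCC)OCC)[C@@]1(C)CCCC(C)(C)[C@@H]1CCC(C)=O.CCOC(=O)C(P(=O)(OCC)OCC)[C@]1(C)CCCC(C)(C)[C@H]1CCC(C)=O
F2 | step 8 | racemic ethyl (4aS*,8aS*)-2,5,5,8a-tetramethyl-3,4,4a,5,6,7,8,8a-octahydronaphthalene-1-carboxylate | CCOC(=O)C1=C(C)CC[C@H]2C(C)(C)CCC[C@]12C.CCOC(=O)C1=C(C)CC[C@@H]2C(C)(C)CCC[C@@]12C
F3 | step 8 | racemic [(4aS*,8aS*)-2,5,5,8a-tetramethyl-3,4,4a,5,6,7,8,8a-octahydronaphthalen-1-yl]methanol | OCC1=C(C)CC[C@H]2C(C)(C)CCC[C@]12C.OCC1=C(C)CC[C@@H]2C(C)(C)CCC[C@@]12C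
F4 | step 2 | tert-butyl 2-(3-chlorobut-2-en-1-yl)-3,3-dimethyl-6-(2-methyl-1,3-dioxolan-2-yl)hexanoate | CC1(CCCC(C)(C)C(CC=C(C)Cl)C(=O)OC(C)(C)C)OCCO1
F5 | step 2 | tert-butyl 2-(3-chlorobut-2-en-1-yl)-3,3-dimethyl-7-oxooctanoate | CC(=O)CCCC(C)(C)C(CC=C(C)Cl)C(=O)OC(C)(C)C
F6 | step 2 | 1-tert-butyl 9-ethyl 2-(3-chlorobut-2-en-1-yl)-8-(diethoxyphosphoryl)-3,3,7-trimethylnon-7-enedioate | CCOC(=O)C(=C(C)CCCC(C)(C)C(CC=C(C)Cl)C(=O)OC(C)(C)C)P(=O)(OCC)OCC
F7 | step 1 | 2,2-dimethyl-5-[2-methyl-5-(2-methyl-1,3-dioxolan-2-yl)pentan-2-yl]-1,3-dioxane-4,6-dione | CC1(CCCC(C)(C)C2C(=O)OC(C)(C)OC2=O)OCCO1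
F8 | step 1 | 2-(tert-butoxycarbonyl)-3,3-dimethyl-6-(2-methyl-1,3-dioxolan-2-yl)hexanoic acid | CC1(CCCC(C)(C)C(C(O)=O)C(=O)OC(C)(C)C)OCCO1
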